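**Retrosynthetic overview** (chroman numbering is used throughout; C1'' is the CH2 of the isobutyl group)

1. Sideroxylonal A ⇒ (BCl3 demethylation, fourfold Rieche formylation) pentamethyl flavan ⇒ (Friedel–Crafts at C2) 1,3,5-trimethoxybenzene (ring B) + chroman-2-ol ⇒ (3R,4S)-dihydrocoumarin. C2 is set last and corrects itself through reversible O1–C2 heterolysis.
2. Pyran ring O1–C2–C3–C4–C4a–C8a ⇒ four-membered carbocycle C2–C3–C4–C1''. The link is an enantioselective rhodium-catalysed ring enlargement of a meso 3-(2-hydroxyaryl)-2,4-diisopropylcyclobutanone.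
3. Enabling feature: C4 carries two like arms, C3H(i-Pr) and C1''H2(i-Pr), that differ only in the C3–C2 bond. Tying both arms to C2 gives a Cs-symmetric ketone in which O1 of ring A lies across the ring from C2, and whose stable all-trans form maps onto the demanding 3,4-cis relation.
4. Cyclobutanone ⇒ keteniminium–styrene [2+2] (isovaleramide + E-aryl-3-methylbutene), with base equilibration of both α-centres. Styrene ⇒ 4,6-dimethoxysalicylaldehyde + i-BuMgBr.
5. Order of ring formation: rings A and B are bought, the cyclobutane is made in step 4, and the pyran ring follows by ring enlargement in step 6.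

Key step: step 6

Assumption: the sense of induction of the bisphosphine in step 6 cannot be derived from first principles. (R)-DTBM-SEGPHOS is written, and its commercial antipode is taken if it cleaves the other enantiotopic bond.

Step 1
Reactants: 1 2-hydroxy-4,6-dimethoxybenzaldehyde
Product: 2 2-(benzyloxy)-4,6-dimethoxybenzaldehyde
Conditions: BnBr, K2CO3, DMF, 60 °C
Reagents that add atoms: benzyl bromide, BrCc1ccccc1
Why: Williamson ether synthesis on the chelated phenol, which masks the future O1 through the organometallic and electrophilic steps with a group that is later removed under neutral conditions.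

Step 2
Reactants: 2 2-(benzyloxy)-4,6-dimethoxybenzaldehyde
Product: 5 1-(benzyloxy)-3,5-dimethoxy-2-[(1E)-3-methylbut-1-en-1-yl]benzene, via bromomagnesium alkoxide 3 (not isolated), via benzylic mesylate 4 (not isolated)
Conditions: i-BuMgBr, THF, 0 °C; then Et3N, MsCl, 0 to 40 °C, same flask
Reagents that add atoms: isobutylmagnesium bromide, CC(C)C[Mg]Br
Why: Grignard addition followed by sulfonylation of the alkoxide; the trialkoxybenzylic mesylate ionises at once and loses a proton from its only β-carbon (E1 elimination in basic medium, so no cationic dimerisation), and the E-alkene should form because the Z-form suffers allylic strain with both ortho substituents.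

Step 3
Reactants: 6 3-methylbutanoyl chloride
Product: 7 N,N,3-trimethylbutanamide
Conditions: Me2NH (2 M in THF, excess), CH2Cl2, 0 °C
Reagents that add atoms: dimethylamine, CNC
Why: simple acylation of a secondary amine by an acid chloride, giving the tertiary amide needed for keteniminium formation.

Step 4
Reactants: 5 1-(benzyloxy)-3,5-dimethoxy-2-[(1E)-3-methylbut-1-en-1-yl]benzene; 7 N,N,3-trimethylbutanamide
Product: 11 (2R,3s,4S)-3-[2-(benzyloxy)-4,6-dimethoxyphenyl]-2,4-di(propan-2-yl)cyclobutan-1-one (meso, both isopropyl groups trans to the aryl group), via keteniminium triflate 8 (not isolated), via cyclobutaniminium triflate 9 (not isolated), via cyclobutanone epimer mixture 10 (not isolated)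
Conditions: Tf2O, 2,4,6-collidine, ClCH2CH2Cl, −20 to 80 °C; H2O, 60 °C; organic phase, DBU (20 mol %), 40 °C
Reagents that add atoms: water, O
Why: keteniminium–alkene [2+2] cycloaddition in which the nucleophilic β-carbon of the styrene attacks the central carbon of 8 and the enamine carbon closes onto the benzylic cation, which fixes the 2,4-diisopropyl-3-aryl pattern, and because both α-stereocentres are epimerisable DBU should funnel every diastereomer of 10 into the least strained all-trans meso ketone.

Step 5
Reactants: 11 meso benzyl ether cyclobutanone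
Product: 12 (2R,3s,4S)-3-(2-hydroxy-4,6-dimethoxyphenyl)-2,4-di(propan-2-yl)cyclobutan-1-one (meso)
Conditions: H2 (1 atm), Pd/C, EtOAc, rt
Reagents that add atoms: none
Why: hydrogenolysis of a benzyl aryl ether under neutral conditions, which leaves the ketone, the strained ring and the two α-centres untouched.

Step 6
Reactants: 12 meso 3-(2-hydroxy-4,6-dimethoxyphenyl)-2,4-di(propan-2-yl)cyclobutan-1-one
Product: 14 (3R,4S)-5,7-dimethoxy-4-(2-methylpropyl)-3-(propan-2-yl)chroman-2-one, via bridged hemiketal 13 (not isolated)
Conditions: [Rh(OH)(cod)]2 (2.5 mol %), (R)-DTBM-SEGPHOS (6 mol %), toluene, 25 to 40 °C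
Reagents that add atoms: none
Why: Proposed new method: the monovalent rhodium hydroxide exchanges with the phenol of 12, the rhodium aryloxide adds O1 to the strained carbonyl carbon C2 from the aryl-bearing face (rhodium salt of 13), β-carbon elimination breaks one of the two enantiotopic C2–CH(i-Pr) bonds, and the phenol of the next substrate molecule protonates the secondary alkylrhodium, so that 12 is isomerised to 14 without any added atom. The closest known reaction type is the rhodium/chiral bisphosphine-catalysed addition/β-carbon elimination of 3-(2-hydroxyaryl)cyclobutanones that are unsubstituted at the α-carbons, which gives 3,4-dihydrocoumarins; new here are the cleavage of a C(O)–C(secondary) bond and an alkylrhodium that carries β-hydrogens. The pyranone ring forms by transannular 6-exo-trig attack of O1 on C2 and becomes monocyclic when the C2–C1'' bridge is cut, so the carbocycle C2–C3–C4–C1'' (four atoms) is enlarged to O1–C2–C3–C4–C4a–C8a (six atoms) while C1'' becomes the CH2 of the isobutyl group, driven by release of roughly 25 kcal/mol of ring strain. No bond to C3 or C4 is made or broken, so the 3,4-cis relation follows from the all-trans geometry of 12 (isopropyl trans to aryl on the four-membered ring equals isopropyl cis to isobutyl on the six-membered ring), and the absolute configuration (3R,4S) is decided solely by which enantiotopic bond, here the one to the S-configured α-carbon, the chiral ligand pocket presents to rhodium. The step needs bond selection (ligand control, sharpened by the isopropyl group next to each candidate bond), hemiketalate formation faster than retro-Michael opening of a C4–Cα bond towards an ortho-quinone methide (neutral medium, ambient temperature, O1 held within reach of C2), and protonolysis faster than loss of alkene (a phenol as stoichiometric proton source, both ortho positions of ring A blocked so that no 1,4-rhodium shift can divert the alkylrhodium). If β-hydride elimination and re-insertion intervene, they are suprafacial on the bound alkene, keep C4 intact and end at the rhodium enolate, whose protonation anti to the pseudo-axial isobutyl group should again give the cis-lactone.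

Step 7
Reactants: 14 (3R,4S)-5,7-dimethoxy-4-(2-methylpropyl)-3-(propan-2-yl)chroman-2-one
Product: 15 (3R,4S)-5,7-dimethoxy-4-(2-methylpropyl)-3-(propan-2-yl)chroman-2-ol (anomer mixture)
Conditions: i-Bu2AlH (1.1 equiv), toluene, −78 °C; aq. potassium sodium tartrate
Reagents that add atoms: none
Why: partial reduction of a dihydrocoumarin to the 2-chromanol at low temperature, a non-basic operation that should not touch the epimerisable C3 centre.

Step 8
Reactants: 15 (3R,4S)-chroman-2-ol; 16 1,3,5-trimethoxybenzene
Product: 18 (2R,3R,4S)-5,7-dimethoxy-4-(2-methylpropyl)-3-(propan-2-yl)-2-(2,4,6-trimethoxyphenyl)chroman, via oxocarbenium triflate 17 (not isolated)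
Conditions: 16 (3 equiv), TfOH (5 mol %), CH2Cl2, −40 to 0 °C
Reagents that add atoms: none
Why: Friedel–Crafts arylation of the cyclic oxocarbenium ion 17, in which attack anti to the pseudo-axial C4 isobutyl group gives the 2,3-trans product and reversible acid-induced O1–C2 heterolysis (benzylic cation stabilised by ring B) should correct any cis isomer to the same best half-chair (C2 and C3 equatorial, C4 pseudo-axial away from the C5 methoxy group).

Step 9
Reactants: 18 pentamethyl flavan
Product: 19 (2R,3R,4S)-2-(3,5-diformyl-2,4,6-trimethoxyphenyl)-5,7-dimethoxy-4-(2-methylpropyl)-3-(propan-2-yl)chroman-6,8-dicarbaldehyde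
Conditions: Cl2CHOMe (12 equiv), TiCl4 (12 equiv), CH2Cl2, −78 to 0 °C; aq. HCl
Reagents that add atoms: dichloromethyl methyl ether, COC(Cl)Cl; water, O
Why: Rieche formylation, known for the double formylation of 5,7-dimethoxychromans and 2-alkyl-1,3,5-trimethoxybenzenes, should fill all four free positions because each lies ortho/para to three oxygen donors and only meta to a formyl group already present, and the first formyl group on ring B damps O1–C2 ionisation.

Step 10
Reactants: 19 tetraaldehyde pentamethyl ether
Product: 20 sideroxylonal A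
Conditions: BCl3 (15 equiv), CH2Cl2, −78 °C to rt; H2O
Reagents that add atoms: none
Why: chelation-assisted aryl methyl ether cleavage works here because every methoxy group is ortho to a formyl group, and should O1–C2 open under the Lewis acid, the symmetric ring A phenol re-closes on work-up to the same 2,3-trans chroman.

**Compound list**

1 | 2-hydroxy-4,6-dimethoxybenzaldehyde | COc1cc(O)c(C=O)c(OC)c1 | starting material
2 | 2-(benzyloxy)-4,6-dimethoxybenzaldehyde | COc1cc(OCc2ccccc2)c(C=O)c(OC)c1 | intermediate
3 | bromomagnesium 1-[2-(benzyloxy)-4,6-dimethoxyphenyl]-3-methylbutan-1-olate (racemic) | CC(C)CC(O[Mg]Br)c1c(OCc2ccccc2)cc(OC)cc1OC | intermediate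
4 | 1-[2-(benzyloxy)-4,6-dimethoxyphenyl]-3-methylbutyl methanesulfonate (racemic) | CC(C)CC(OS(C)(=O)=O)c1c(OCc2ccccc2)cc(OC)cc1OC | intermediate
5 | 1-(benzyloxy)-3,5-dimethoxy-2-[(1E)-3-methylbut-1-en-1-yl]benzene | CC(C)/C=C/c1c(OCc2ccccc2)cc(OC)cc1OC | intermediate
6 | 3-methylbutanoyl chloride | CC(C)CC(=O)Cl | starting material
7 | N,N,3-trimethylbutanamide | CC(C)CC(=O)N(C)C | intermediate
8 | isopropylketene dimethyliminium triflate | CC(C)C=C=[N+](C)C.[O-]S(=O)(=O)C(F)(F)F | intermediate
9 | 3-[2-(benzyloxy)-4,6-dimethoxyphenyl]-2,4-di(propan-2-yl)cyclobutylidene(dimethyl)ammonium triflate (diastereomer mixture) | CC(C)C1C(c2c(OCc3ccccc3)cc(OC)cc2OC)C(C(C)C)C1=[N+](C)C.[O-]S(=O)(=O)C(F)(F)F | intermediate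
10 | 3-[2-(benzyloxy)-4,6-dimethoxyphenyl]-2,4-di(propan-2-yl)cyclobutan-1-one (epimer mixture) | CC(C)C1C(c2c(OCc3ccccc3)cc(OC)cc2OC)C(C(C)C)C1=O | intermediate
11 | (2R,3s,4S)-3-[2-(benzyloxy)-4,6-dimethoxyphenyl]-2,4-di(propan-2-yl)cyclobutan-1-one (meso, all-trans) | O=C1[C@@H](C(C)C)[C@H](c2c(OCc3ccccc3)cc(OC)cc2OC)[C@H]1C(C)C | intermediate
12 | (2R,3s,4S)-3-(2-hydroxy-4,6-dimethoxyphenyl)-2,4-di(propan-2-yl)cyclobutan-1-one (meso, all-trans) | O=C1[C@@H](C(C)C)[C@H](c2c(O)cc(OC)cc2OC)[C@H]1C(C)C | intermediate
13 | bridged hemiketal of 12 (benzo-fused 2-oxabicyclo[3.1.1]heptan-1-ol, meso; O1 bonded to the former carbonyl carbon) | O[C@@]12Oc3cc(OC)cc(OC)c3[C@@H]([C@@H]1C(C)C)[C@H]2C(C)C | intermediate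
14 | (3R,4S)-5,7-dimethoxy-4-(2-methylpropyl)-3-(propan-2-yl)chroman-2-one | CC(C)C[C@@H]1c2c(OC)cc(OC)cc2OC(=O)[C@@H]1C(C)C | intermediate
15 | (3R,4S)-5,7-dimethoxy-4-(2-methylpropyl)-3-(propan-2-yl)chroman-2-ol (anomer mixture) | CC(C)C[C@@H]1c2c(OC)cc(OC)cc2OC(O)[C@@H]1C(C)C | intermediate
16 | 1,3,5-trimethoxybenzene | COc1cc(OC)cc(OC)c1 | starting material
17 | (3R,4S)-5,7-dimethoxy-4-(2-methylpropyl)-3-(propan-2-yl)-3,4-dihydrochromenylium triflate | CC(C)C[C@@H]1c2c(OC)cc(OC)cc2[O+]=C[C@@H]1C(C)C.[O-]S(=O)(=O)C(F)(F)F | intermediate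
18 | (2R,3R,4S)-5,7-dimethoxy-4-(2-methylpropyl)-3-(propan-2-yl)-2-(2,4,6-trimethoxyphenyl)chroman | CC(C)C[C@@H]1c2c(OC)cc(OC)cc2O[C@@H](c2c(OC)cc(OC)cc2OC)[C@@H]1C(C)C | intermediate
19 | (2R,3R,4S)-2-(3,5-diformyl-2,4,6-trimethoxyphenyl)-5,7-dimethoxy-4-(2-methylpropyl)-3-(propan-2-yl)chroman-6,8-dicarbaldehyde | CC(C)C[C@@H]1c2c(OC)c(C=O)c(OC)c(C=O)c2O[C@@H](c2c(OC)c(C=O)c(OC)c(C=O)c2OC)[C@@H]1C(C)C | intermediate
20 | sideroxylonal A, (2R,3R,4S) | CC(C)C[C@@H]1c2c(O)c(C=O)c(O)c(C=O)c2O[C@@H](c2c(O)c(C=O)c(O)c(C=O)c2O)[C@@H]1C(C)C | target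

Total step count: 10.
Longest linear sequence: 9 (steps 1, 2, 4, 5, 6, 7, 8, 9, 10).

**Steps most likely to fail**

**Step 6.** The secondary alkylrhodium may undergo β-hydride elimination followed by dissociation of the alkene, which would erode C4 and give dehydrogenated by-products. The ligand may discriminate the two enantiotopic bonds too weakly. The aryloxide may also open the four-membered ring in a retro-Michael sense.

The fallback uses known chemistry only, sets out from 11 and comes back at 14.
- A catalytic asymmetric Baeyer–Villiger oxidation (chiral phosphoric acid, aq. H2O2, CHCl3, −40 °C) desymmetrises 11 by oxygen insertion into one enantiotopic C(O)–CH bond with retention, giving the γ-lactone F1.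
- Me3Al/MeNHOMe·HCl opens it to the hydroxy Weinreb amide F2.
- 1,1'-Thiocarbonyldiimidazole (DMAP, toluene, 80 °C) gives the imidazolylthiocarbonate F3.
- Barton–McCombie deoxygenation (Bu3SnH, AIBN, toluene, 90 °C) gives the amide F4, in which the former ring carbon is already the isobutyl CH2.
- H2, Pd/C frees the phenol amide F5, and p-TsOH in warm toluene closes it to 14 by acyl transfer to O1.

**Step 4.** The keteniminium ion may acylate the electron-rich arene in a Friedel–Crafts sense. Alternatively, the strongly stabilised benzylic cation may fail to close the strained ring and lose a proton to an open-chain aminodiene.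

The fallback sets out from 5 and comes back at 10.
- Bromo(isopropyl)ketene, generated from 2-bromo-3-methylbutanoyl chloride and Et3N in hexane/CH2Cl2, is a neutral and more electrophilic 2π partner.
- It undergoes the known haloketene–alkene [2+2] cycloaddition with the same regiochemistry to give the bromocyclobutanone F6.
- Zn in AcOH removes the bromine to give 10, which is equilibrated with DBU to 11 as before.

**Step 9.** The fourth formylation may stall. TiCl4 may also trigger O1–C2 heterolysis followed by proton loss from C3 (erosion of C3) or retro-Friedel–Crafts loss of ring B.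

The fallback sets out from 18 and comes back at 20, with the order of events reversed.
- BBr3 (CH2Cl2, −78 °C to rt) first gives the pentaphenol F7.
- Its far more nucleophilic free phloroglucinol rings are then exhaustively formylated under the mild Vilsmeier–Haack conditions known for the diformylation of phloroglucinols (POCl3, DMF, EtOAc, 0 °C to rt; H2O).
- This gives 20 directly without a final deprotection.

**Further compounds**

F1 | step 6 | (3R,4S,5S)-4-[2-(benzyloxy)-4,6-dimethoxyphenyl]-3,5-di(propan-2-yl)oxolan-2-one | O=C1O[C@@H](C(C)C)[C@H](c2c(OCc3ccccc3)cc(OC)cc2OC)[C@H]1C(C)C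
F2 | step 6 | (2R,3S,4S)-3-[2-(benzyloxy)-4,6-dimethoxyphenyl]-4-hydroxy-N-methoxy-N,5-dimethyl-2-(propan-2-yl)hexanamide | CON(C)C(=O)[C@H](C(C)C)[C@@H](c1c(OCc2ccccc2)cc(OC)cc1OC)[C@@H](O)C(C)C
F3 | step 6 | O-(imidazol-1-ylthiocarbonyl) derivative of F2 | CON(C)C(=O)[C@H](C(C)C)[C@@H](c1c(OCc2ccccc2)cc(OC)cc1OC)[C@@H](OC(=S)n1ccnc1)C(C)C
F4 | step 6 | (2R,3S)-3-[2-(benzyloxy)-4,6-dimethoxyphenyl]-N-methoxy-N,5-dimethyl-2-(propan-2-yl)hexanamide | CON(C)C(=O)[C@H](C(C)C)[C@@H](c1c(OCc2ccccc2)cc(OC)cc1OC)CC(C)C
F5 | step 6 | (2R,3S)-3-(2-hydroxy-4,6-dimethoxyphenyl)-N-methoxy-N,5-dimethyl-2-(propan-2-yl)hexanamide | CON(C)C(=O)[C@H](C(C)C)[C@@H](c1c(O)cc(OC)cc1OC)CC(C)C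
F6 | step 4 | 3-[2-(benzyloxy)-4,6-dimethoxyphenyl]-2-bromo-2,4-di(propan-2-yl)cyclobutan-1-one (racemic diastereomer mixture) | CC(C)C1C(=O)C(Br)(C(C)C)C1c1c(OCc2ccccc2)cc(OC)cc1OC
F7 | step 9 | (2R,3R,4S)-4-(2-methylpropyl)-3-(propan-2-yl)-2-(2,4,6-trihydroxyphenyl)chroman-5,7-diol | CC(C)C[C@@H]1c2c(O)cc(O)cc2O[C@@H](c2c(O)cc(O)cc2O)[C@@H]1C(C)C
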